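**Retrosynthetic overview**
- The free phenol comes from its 7-O-benzyl ether. The pyran ring (ring C) is cut at C3–C4 and closed by an enantioselective radical C–H alkylation. C4 is carried as a formyl carbon (then tosylhydrazone, then diazo carbon) and C3 as a plain benzylic CH2 group.
- Enabling feature: C3–C4 is the central bond of a bibenzyl unit. C4 sits on C4a of ring A, so a radical there is benzylic. C3–H is benzylic to the electron-rich ring B, is the weakest C–H bond of the O1–C2–C3 chain, and lies 1,6 to C4 along C4–C4a–C8a–O1–C2–C3.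
- The open precursor is cut at O1–C2 (Mitsunobu) into a ring A salicylaldehyde and a ring B 2-arylethanol.
- The ring A piece comes from 2-methoxyresorcinol (monobenzylation, ortho-formylation). The ring B piece comes from 1,2,3,4-tetramethoxybenzene (ortho-lithiation, oxirane).
- Ring order: rings A and B are bought. Ring C is the only ring formed, together with the only stereocentre, in the key step.

Key step: step 6

Assumption: 2-methoxyresorcinol and 1,2,3,4-tetramethoxybenzene are taken as purchasable. The sense of induction of the cobalt porphyrin cannot be predicted for this ring size, so the ligand antipode that delivers (3S) is to be used (both antipodes are accessible).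

Step 1
Reactants: 1 2-methoxybenzene-1,3-diol (2-methoxyresorcinol)
Product: 2 3-(benzyloxy)-2-methoxyphenol
Conditions: BnBr (1.0 equiv), K2CO3 (1.0 equiv), acetone, reflux
Reagents that add atoms: benzyl bromide, BrCc1ccccc1
Why: Williamson ether synthesis on a diol whose two OH groups are equivalent by symmetry, so only the degree of alkylation has to be controlled, and the monoether should be separable from diether and recovered 1.

Step 2
Reactants: 2 3-(benzyloxy)-2-methoxyphenol
Product: 3 4-(benzyloxy)-2-hydroxy-3-methoxybenzaldehyde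
Conditions: MgCl2, Et3N, (CH2O)n, MeCN, reflux; aq HCl work-up
Reagents that add atoms: paraformaldehyde (as formaldehyde), C=O
Why: Magnesium-mediated ortho-formylation of a phenol (Casnati–Skattebøl reaction), in which the magnesium phenoxide delivers formaldehyde only ortho to the free OH and only one ortho position is open, so a single regioisomer should form.

Step 3
Reactants: 4 1,2,3,4-tetramethoxybenzene
Product: 6 2-(2,3,4,5-tetramethoxyphenyl)ethan-1-ol, via aryllithium 5 (not isolated)
Conditions: n-BuLi, TMEDA, THF, 0 °C; oxirane, -78 °C to rt; then H2O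
Reagents that add atoms: oxirane, C1CO1
Why: Directed ortho-metalation next to a methoxy group (the two free ring positions are equivalent), followed by SN2 opening of oxirane by the aryllithium, installs the C3–C2 unit in one flask.

Step 4
Reactants: 3 4-(benzyloxy)-2-hydroxy-3-methoxybenzaldehyde, 6 2-(2,3,4,5-tetramethoxyphenyl)ethan-1-ol
Product: 7 4-(benzyloxy)-3-methoxy-2-[2-(2,3,4,5-tetramethoxyphenyl)ethoxy]benzaldehyde
Conditions: PPh3, DIAD, THF, 0 °C to rt
Reagents that add atoms: none
Why: Mitsunobu etherification, in which the acidic chelated phenol of 3 is alkylated by the primary alkoxyphosphonium ion derived from 6 under neutral conditions that leave the aldehyde untouched, forming O1–C2.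

Step 5
Reactants: 7 4-(benzyloxy)-3-methoxy-2-[2-(2,3,4,5-tetramethoxyphenyl)ethoxy]benzaldehyde
Product: 8 (E)-N'-{4-(benzyloxy)-3-methoxy-2-[2-(2,3,4,5-tetramethoxyphenyl)ethoxy]benzylidene}-4-methylbenzenesulfonohydrazide
Conditions: TsNHNH2, MeOH, rt
Reagents that add atoms: 4-methylbenzenesulfonohydrazide, Cc1ccc(cc1)S(=O)(=O)NN
Why: Condensation of an aromatic aldehyde with tosylhydrazide should give the bench-stable (E)-hydrazone, the diazo precursor for a Bamford–Stevens type release.

Step 6
Reactants: 8 (E)-N'-{4-(benzyloxy)-3-methoxy-2-[2-(2,3,4,5-tetramethoxyphenyl)ethoxy]benzylidene}-4-methylbenzenesulfonohydrazide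
Product: 10 (3S)-7-(benzyloxy)-8-methoxy-3-(2,3,4,5-tetramethoxyphenyl)-3,4-dihydro-2H-chromene, via aryldiazomethane 9 (not isolated)
Conditions: [Co(3,5-DitBu-ChenPhyrin)] (D2-symmetric chiral amidoporphyrin complex of divalent cobalt, 5 mol %), Cs2CO3 (2 equiv), 1,4-dioxane, 50 °C, argon
Reagents that add atoms: none
Why: Proposed new method: Cs2CO3 converts 8 into aryldiazomethane 9, which the divalent cobalt metalloradical activates with loss of N2 to an α-cobalt (trivalent cobalt alkyl) benzylic radical at C4; this radical abstracts a hydrogen atom from C3 through a seven-membered transition state (1,6-hydrogen atom transfer), and the C3 benzylic radical then displaces cobalt from C4 by homolytic substitution, which forms C3–C4, leaves C4 as CH2 and returns the catalyst. The closest known reaction type is the cobalt porphyrin-catalysed radical C–H alkylation with diazo compounds released from tosylhydrazones, which is established enantioselectively for five-membered rings (1,5-hydrogen transfer) and in racemic form for six-membered nitrogen heterocycles (1,6-hydrogen transfer), but not for chromans. The pyran ring (ring C) closes in a 6-exo-tet radical substitution. The C3 stereocentre is set by the catalyst: the chiral amide pocket of the porphyrin, which can hydrogen-bond to the ortho oxygen O1, should single out the pro-S hydrogen of the C3 methylene group and keep the radical face fixed until retentive substitution gives (3S). The selectivity needed is C3–H over C2–H abstraction (six- against five-ring closure), and the substrate secures it because the abstracting radical is stabilised by ring A, so that removal of the C3–H bond, benzylic to the electron-rich ring B and weaker by roughly 8 kcal/mol, is about thermoneutral or downhill while removal of the α-aryloxy C2–H bond is uphill. β-Scission of the C2–O1 bond in the C3 radical should be slow against ring closure, and the slow release of 9 keeps azine and stilbene formation low.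

Step 7
Reactants: 10 (3S)-7-(benzyloxy)-8-methoxy-3-(2,3,4,5-tetramethoxyphenyl)-3,4-dihydro-2H-chromene
Product: 11 (3S)-8-methoxy-3-(2,3,4,5-tetramethoxyphenyl)-3,4-dihydro-2H-chromen-7-ol
Conditions: H2 (1 atm), 10% Pd/C, EtOAc/MeOH, rt
Reagents that add atoms: none
Why: Catalytic hydrogenolysis of the benzyl aryl ether, under which the chroman C–O and C–C bonds, the methyl ethers and the C3 stereocentre should stay untouched.

**Compound list**
1 | 2-methoxybenzene-1,3-diol | COc1c(O)cccc1O | starting material
2 | 3-(benzyloxy)-2-methoxyphenol | COc1c(O)cccc1OCc1ccccc1 | intermediate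
3 | 4-(benzyloxy)-2-hydroxy-3-methoxybenzaldehyde | O=Cc1ccc(OCc2ccccc2)c(OC)c1O | intermediate
4 | 1,2,3,4-tetramethoxybenzene | COc1ccc(OC)c(OC)c1OC | starting material
5 | (2,3,4,5-tetramethoxyphenyl)lithium | [Li]c1cc(OC)c(OC)c(OC)c1OC | intermediate
6 | 2-(2,3,4,5-tetramethoxyphenyl)ethan-1-ol | OCCc1cc(OC)c(OC)c(OC)c1OC | intermediate
7 | 4-(benzyloxy)-3-methoxy-2-[2-(2,3,4,5-tetramethoxyphenyl)ethoxy]benzaldehyde | O=Cc1ccc(OCc2ccccc2)c(OC)c1OCCc1cc(OC)c(OC)c(OC)c1OC | intermediate
8 | (E)-tosylhydrazone of 7 | Cc1ccc(cc1)S(=O)(=O)N/N=C/c1ccc(OCc2ccccc2)c(OC)c1OCCc1cc(OC)c(OC)c(OC)c1OC | intermediate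
9 | 1-(benzyloxy)-4-(diazomethyl)-2-methoxy-3-[2-(2,3,4,5-tetramethoxyphenyl)ethoxy]benzene | [N-]=[N+]=Cc1ccc(OCc2ccccc2)c(OC)c1OCCc1cc(OC)c(OC)c(OC)c1OC | intermediate
10 | (3S)-7-(benzyloxy)-8-methoxy-3-(2,3,4,5-tetramethoxyphenyl)-3,4-dihydro-2H-chromene | COc1cc([C@H]2COc3c(ccc(OCc4ccccc4)c3OC)C2)c(OC)c(OC)c1OC | intermediate
11 | (3S)-8-methoxy-3-(2,3,4,5-tetramethoxyphenyl)-3,4-dihydro-2H-chromen-7-ol | COc1cc([C@H]2COc3c(ccc(O)c3OC)C2)c(OC)c(OC)c1OC | target

Total step count: 7. Longest linear sequence: 6 (steps 1, 2, 4, 5, 6, 7).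

**Steps most likely to fail**

1. Step 6.
- What may go wrong: hydrogen abstraction at the α-oxygen C2–H position followed by five-ring closure, dimerisation of the diazo compound, or weak facial control in the six-ring radical substitution.
- The fallback uses known chemistry, closes the same C3–C4 bond as an alkene and sets the stereocentre afterwards. It sets out from 3 and from aryllithium 5 and returns at 10.
- Wittig methylenation of 3 (Ph3PCH3Br, KOtBu, THF) gives 3-(benzyloxy)-6-ethenyl-2-methoxyphenol F1.
- Aryllithium 5 is borylated (B(OMe)3, then aq HCl) to (2,3,4,5-tetramethoxyphenyl)boronic acid F2.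
- Suzuki coupling of F2 with 2-bromoprop-2-en-1-ol (Pd(PPh3)4, K2CO3, dioxane/H2O) gives 2-(2,3,4,5-tetramethoxyphenyl)prop-2-en-1-ol F3.
- Mitsunobu union of the two pieces (PPh3, DIAD) gives 1-(benzyloxy)-4-ethenyl-2-methoxy-3-{[2-(2,3,4,5-tetramethoxyphenyl)prop-2-en-1-yl]oxy}benzene F4.
- Ring-closing metathesis with the second-generation Grubbs catalyst RuCl2(=CHPh)(PCy3)(SIMes) in CH2Cl2 gives 7-(benzyloxy)-8-methoxy-3-(2,3,4,5-tetramethoxyphenyl)-2H-chromene F5.
- Asymmetric hydrogenation of this 3-aryl-2H-chromene with [Ir(cod)(tBu-PHOX)]BArF (ligand antipode chosen for (3S)) under H2 in CH2Cl2 leads to 10.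

2. Step 4.
- What may go wrong: sluggish reaction of the doubly ortho-substituted phenol, and elimination of the activated alcohol.
- The fallback sets out from 6 and 3 and returns at 7.
- Alcohol 6 is converted (TsCl, Et3N, DMAP, CH2Cl2) into 2-(2,3,4,5-tetramethoxyphenyl)ethyl 4-methylbenzenesulfonate F6.
- F6 alkylates the preformed potassium phenoxide of 3 (K2CO3, DMF, 60 °C) in a Williamson SN2 reaction.

3. Step 1.
- What may go wrong: double alkylation at the expense of the monoether.
- The fallback sets out from 1, returns at 3 and replaces steps 1 and 2.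
- Vilsmeier–Haack formylation of 1 (POCl3, DMF, MeCN; aqueous hydrolysis) gives 2,4-dihydroxy-3-methoxybenzaldehyde F7.
- The non-chelated and more acidic 4-OH of F7 is benzylated site-selectively (BnBr, KHCO3, MeCN, 60 °C) to give 3.

Further compounds
F1 | step 6 | 3-(benzyloxy)-6-ethenyl-2-methoxyphenol | C=Cc1ccc(OCc2ccccc2)c(OC)c1O
F2 | step 6 | (2,3,4,5-tetramethoxyphenyl)boronic acid | COc1cc(B(O)O)c(OC)c(OC)c1OC
F3 | step 6 | 2-(2,3,4,5-tetramethoxyphenyl)prop-2-en-1-ol | C=C(CO)c1cc(OC)c(OC)c(OC)c1OC
F4 | step 6 | 1-(benzyloxy)-4-ethenyl-2-methoxy-3-{[2-(2,3,4,5-tetramethoxyphenyl)prop-2-en-1-yl]oxy}benzene | C=Cc1ccc(OCc2ccccc2)c(OC)c1OCC(=C)c1cc(OC)c(OC)c(OC)c1OC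
F5 | step 6 | 7-(benzyloxy)-8-methoxy-3-(2,3,4,5-tetramethoxyphenyl)-2H-chromene | COc1cc(C2=Cc3ccc(OCc4ccccc4)c(OC)c3OC2)c(OC)c(OC)c1OC
F6 | step 4 | 2-(2,3,4,5-tetramethoxyphenyl)ethyl 4-methylbenzenesulfonate | Cc1ccc(cc1)S(=O)(=O)OCCc1cc(OC)c(OC)c(OC)c1OC
F7 | step 1 | 2,4-dihydroxy-3-methoxybenzaldehyde | O=Cc1ccc(O)c(OC)c1O
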